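**Retrosynthetic overview**

- The target is cut at the sn-2 ester into (5R,10R,13R)-labd-8-en-15-oic acid and 1-O-acetyl-3-O-benzyl-sn-glycerol (acetic acid opening of (R)-benzyl glycidyl ether); the benzyl ether is removed last.
- The acid goes back through its C8=C17 isomer (acid-catalysed olefin shift) and the 15-ol (oxidation) to ent-copalol, where a hydroxyl-directed asymmetric hydrogenation sets C13.
- ent-Copalol is the hydrolysed product of the key step: a class 2 diterpene cyclase folds (E,E,E)-geranylgeranyl diphosphate, closing ring A (C4–C5) and then ring B (C9–C10) in one operation and setting C5, C9 and C10.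
- Feature on which the strategy rests: the ent-configured trans-decalin (ring A C1–C5 and C10, ring B C5–C10) with quaternary C10 (C20 methyl), gem-dimethyl C4 and the C9 chain ending in oxygenated C15 is the chair–chair fold of a tetraprenyl chain whose C3=C4, C5=C10 and C8=C9 olefins lie where the two ring bonds are needed.
- The diphosphate comes from geranylgeraniol through the allylic chloride.

Key step: step 3

Assumption: the two diphosphates are drawn as free acids but are made, stored and used as ammonium salts near pH 7.5 (the tetrabutylammonium counter-ions of the crude displacement product are taken up by the exchange resin), and the cyclase is taken as a recombinant protein obtained by standard expression in E. coli.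

**Route**

Step 1
Reactants: 1 (2E,6E,10E)-geranylgeraniol
Product: 2 (2E,6E,10E)-geranylgeranyl chloride
Conditions: NCS (1.1 equiv), Me2S (1.2 equiv), CH2Cl2, −40 → 0 °C
Reagents that add atoms: N-chlorosuccinimide, O=C1CCC(=O)N1Cl
Why: Corey–Kim chlorination: the chlorosulfonium salt activates the primary allylic hydroxyl and chloride displaces it by SN2 at the carbinol carbon (C15 in labdane numbering), so the adjacent E olefin should be neither transposed nor isomerised.

Step 2
Reactants: 2 (2E,6E,10E)-geranylgeranyl chloride
Product: 3 (2E,6E,10E)-geranylgeranyl diphosphate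
Conditions: (Bu4N)3HP2O7 (2 equiv), MeCN, rt; then cation-exchange resin (NH4+ form), cellulose chromatography (iPrOH/MeCN/aq NH4HCO3)
Reagents that add atoms: tris(tetrabutylammonium) hydrogen diphosphate, CCCC[N+](CCCC)(CCCC)CCCC.CCCC[N+](CCCC)(CCCC)CCCC.CCCC[N+](CCCC)(CCCC)CCCC.OP(=O)([O-])OP(=O)([O-])[O-]
Why: SN2 displacement of the primary allylic chloride by the diphosphate anion in a dipolar aprotic solvent; attack at C15 rather than SN2′ keeps the E olefin, and ion exchange gives the ammonium salt that the enzyme accepts.

Step 3
Reactants: 3 (2E,6E,10E)-geranylgeranyl diphosphate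
Product: 4 ent-copalyl diphosphate, (5R,9R,10R,13E)-labda-8(17),13-dien-15-yl diphosphate
Conditions: recombinant ent-copalyl diphosphate synthase (N-terminally truncated Arabidopsis thaliana enzyme from E. coli), 50 mM HEPES pH 7.5, 0.1 mM MgCl2, 10% glycerol, 5 mM DTT, 30 °C, 3 added by syringe pump (kept ≤ 20 µM); ultrafiltration, C18 solid-phase extraction
Reagents that add atoms: none
Why: The enzyme's general acid (the central aspartate of the DXDD motif) protonates C3 of the C3=C4 olefin of a substrate held in a chair–chair fold; C5 of the C5=C10 olefin then adds to the C4 cation (C4–C5 bond, 6-endo-trig, ring A), C9 of the C8=C9 olefin adds to the C10 cation (C9–C10 bond, 6-endo-trig, ring B), and the C8 cation loses a C17 proton to the active-site base to leave the exocyclic C8=C17 olefin. The closest laboratory reaction type is the proton-initiated cationic polyene cyclization of the Stork–Eschenmoser kind, and here it is the native reaction of a class 2 diterpene cyclase on its natural substrate. Each E olefin is attacked in an antiperiplanar sense, so H5 and the C20 methyl on C10 come out trans (trans-decalin) and H9 trans to C20 with the C11 chain equatorial, which fixes the relative configuration of C5, C9 and C10. The absolute configuration (5R,9R,10R, the ent series) is set by the active site, which binds the chain in the fold antipodal to that of the normal-series cyclases and protonates one enantioface of C3=C4 only. The step needs three selectivities, namely to stop at the bicycle, to leave the C13=C14 allylic diphosphate alone and to deprotonate at C17 rather than C7 or C9; the magnesium-bound diphosphate holds C15 away from the cation path, the enzyme has no ionisation site for it, and the position of the base decides the olefin. Substrate 3 is fed slowly and MgCl2 is kept low because cyclases of this class are inhibited by excess substrate together with magnesium ion.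

Step 4
Reactants: 4 ent-copalyl diphosphate
Product: 5 ent-copalol, (5R,9R,10R,13E)-labda-8(17),13-dien-15-ol
Conditions: calf intestinal alkaline phosphatase, 0.1 M Tris buffer pH 8.5, 1 mM MgCl2, 37 °C; hexane extraction
Reagents that add atoms: none
Why: Enzymatic phosphate monoester hydrolysis cleaves the P–O bonds and not the allylic C15–O bond, so no allyl cation forms, the 13E olefin is neither transposed nor isomerised, and the acid-sensitive exocyclic olefin is untouched.

Step 5
Reactants: 5 ent-copalol
Product: 6 (5R,9R,10R,13R)-labd-8(17)-en-15-ol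
Conditions: Ru(OAc)2[(S)-BINAP] (1 mol%), H2 (100 atm), MeOH/H2O 95:5, 20 °C
Reagents that add atoms: none
Why: Noyori asymmetric hydrogenation of an allylic alcohol: the hydroxyl binds ruthenium and, with the (S)-ligand, the 13E olefin should take hydrogen on the face that gives 13R (the sense in which geraniol gives (R)-citronellol), under catalyst control; the C8=C17 olefin has no directing group and should not be reduced.

Step 6
Reactants: 6 (5R,9R,10R,13R)-labd-8(17)-en-15-ol
Product: 8 (5R,9R,10R,13R)-labd-8(17)-en-15-oic acid, via labd-8(17)-en-15-al 7 (not isolated)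
Conditions: TEMPO (0.2 equiv), PhI(OAc)2 (2.2 equiv), MeCN/H2O 1:1, rt
Reagents that add atoms: water, O
Why: Oxoammonium (TEMPO) oxidation with a hypervalent iodine co-oxidant takes the primary alcohol to aldehyde 7, whose hydrate is oxidised on to the acid in the aqueous medium; the isolated C8=C17 olefin should not be attacked and C13, β to the carbonyl, cannot epimerise.

Step 7
Reactants: 8 (5R,9R,10R,13R)-labd-8(17)-en-15-oic acid
Product: 9 (5R,10R,13R)-labd-8-en-15-oic acid
Conditions: HI (57% aq, 0.2 equiv), benzene, 60 °C, followed by 1H NMR until the =CH2 signals no longer decrease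
Reagents that add atoms: none
Why: Acid-catalysed olefin isomerisation: reversible Markovnikov protonation at C17 gives the tertiary C8 cation (or its iodide) and loss of H9 leads to the tetrasubstituted C8=C9 olefin, expected to be the thermodynamic sink of the positional isomers; the C9 stereocenter is given up by design and C5, C10 and C13 are not involved.

Step 8
Reactants: 10 (R)-benzyl glycidyl ether
Product: 11 (2S)-3-(benzyloxy)-2-hydroxypropyl acetate (1-O-acetyl-3-O-benzyl-sn-glycerol)
Conditions: AcOH (1.5 equiv), Et4NBr (5 mol%), toluene, 90 °C
Reagents that add atoms: acetic acid, CC(=O)O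
Why: Halide/carboxylate-catalysed opening of a terminal epoxide by a carboxylic acid: acetate attacks the unsubstituted ring CH2 by SN2, so C2 keeps its spatial arrangement (the descriptor changes from R to S only because CH2OAc outranks CH2OBn).

Step 9
Reactants: 9 (5R,10R,13R)-labd-8-en-15-oic acid; 11 (2S)-3-(benzyloxy)-2-hydroxypropyl acetate
Product: 12 (2S)-1-acetoxy-3-(benzyloxy)propan-2-yl (5R,10R,13R)-labd-8-en-15-oate
Conditions: DCC (1.2 equiv), DMAP (0.1 equiv), CH2Cl2, 0 °C → rt
Reagents that add atoms: none
Why: Steglich esterification (carbodiimide activation, DMAP acyl transfer) of an unhindered β-branched acid with the secondary hydroxyl under neutral, cold conditions that should not let the primary acetate migrate; no stereocenter is involved.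

Step 10
Reactants: 12 (2S)-1-acetoxy-3-(benzyloxy)propan-2-yl (5R,10R,13R)-labd-8-en-15-oate
Product: 13 (2S)-1-acetoxy-3-hydroxypropan-2-yl (5R,10R,13R)-labd-8-en-15-oate (target)
Conditions: H2 (1 atm), Pd/C (10%), EtOAc, 0 °C → rt; filtration; short column on boric-acid-treated SiO2, stored cold
Reagents that add atoms: none
Why: Hydrogenolysis of the benzyl ether over palladium under neutral conditions: the hindered tetrasubstituted C8=C9 olefin should not be reduced at 1 atm, and the cold, acid- and base-free work-up is chosen to keep the sn-2 ester in place next to the freed hydroxyl.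

**Compound list**

1 | (2E,6E,10E)-geranylgeraniol | CC(C)=CCC/C(C)=C/CC/C(C)=C/CC/C(C)=C/CO | starting material
2 | (2E,6E,10E)-geranylgeranyl chloride | CC(C)=CCC/C(C)=C/CC/C(C)=C/CC/C(C)=C/CCl | intermediate
3 | (2E,6E,10E)-geranylgeranyl diphosphate (drawn as free acid) | CC(C)=CCC/C(C)=C/CC/C(C)=C/CC/C(C)=C/COP(=O)(O)OP(=O)(O)O | intermediate
4 | ent-copalyl diphosphate, (5R,9R,10R,13E)-labda-8(17),13-dien-15-yl diphosphate (drawn as free acid) | C/C(=C\COP(=O)(O)OP(=O)(O)O)CC[C@@H]1C(=C)CC[C@@H]2C(C)(C)CCC[C@@]12C | intermediate
5 | ent-copalol, (5R,9R,10R,13E)-labda-8(17),13-dien-15-ol | C/C(=C\CO)CC[C@@H]1C(=C)CC[C@@H]2C(C)(C)CCC[C@@]12C | intermediate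
6 | (5R,9R,10R,13R)-labd-8(17)-en-15-ol | OCC[C@H](C)CC[C@@H]1C(=C)CC[C@@H]2C(C)(C)CCC[C@@]12C | intermediate
7 | (5R,9R,10R,13R)-labd-8(17)-en-15-al | O=CC[C@H](C)CC[C@@H]1C(=C)CC[C@@H]2C(C)(C)CCC[C@@]12C | intermediate (not isolated)
8 | (5R,9R,10R,13R)-labd-8(17)-en-15-oic acid | OC(=O)C[C@H](C)CC[C@@H]1C(=C)CC[C@@H]2C(C)(C)CCC[C@@]12C | intermediate
9 | (5R,10R,13R)-labd-8-en-15-oic acid | OC(=O)C[C@H](C)CCC1=C(C)CC[C@@H]2C(C)(C)CCC[C@@]12C | intermediate
10 | (R)-benzyl glycidyl ether, (2R)-2-[(benzyloxy)methyl]oxirane | C1[C@H](COCc2ccccc2)O1 | starting material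
11 | (2S)-3-(benzyloxy)-2-hydroxypropyl acetate | CC(=O)OC[C@H](COCc1ccccc1)O | intermediate
12 | (2S)-1-acetoxy-3-(benzyloxy)propan-2-yl (5R,10R,13R)-labd-8-en-15-oate | CC(=O)OC[C@H](COCc1ccccc1)OC(=O)C[C@H](C)CCC1=C(C)CC[C@@H]2C(C)(C)CCC[C@@]12C | intermediate
13 | (2S)-1-acetoxy-3-hydroxypropan-2-yl (5R,10R,13R)-labd-8-en-15-oate | CC(=O)OC[C@H](CO)OC(=O)C[C@H](C)CCC1=C(C)CC[C@@H]2C(C)(C)CCC[C@@]12C | target

**Step count**

Total: 10 steps. Longest linear sequence: 9 steps (steps 1–7, 9 and 10, from geranylgeraniol 1); step 8 is the one-step side branch.

**Steps most likely to fail**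

Step 3 (key step). Turnover may stall at preparative loading: the amphiphilic substrate aggregates and, with magnesium ion, inhibits the cyclase, the product is released slowly, and adventitious phosphatase activity in the enzyme preparation can hydrolyse 3 back to 1 before it is cyclised. Fallback: the same cyclization is run inside a cell instead of on isolated 3. An E. coli strain carrying a heterologous mevalonate pathway, a geranylgeranyl diphosphate synthase and the same ent-copalyl diphosphate synthase is grown on glycerol under a dodecane overlay. In the cell 3 is formed at a low steady-state concentration and cyclised to 4, host phosphatases hydrolyse 4, and ent-copalol 5 is recovered from the overlay. This fallback does not set out from a numbered compound (it replaces steps 1 to 4, the carbon source being glycerol), makes no compound outside the list (F0), and comes back to the route at 5.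

Step 7. The equilibration may not select cleanly: loss of a C7 proton gives the trisubstituted C7=C8 isomer, which is hard to separate from 9, and on long acid exposure the C8 cation can start backbone shifts (hydride from C9, then methyl from C10). Fallback, setting out from acid 8 and coming back at acid 9, builds the C8=C9 olefin without a free tertiary C8 cation. Acid 8 is methylated (Me3SiCHN2, MeOH/toluene) to methyl (5R,9R,10R,13R)-labd-8(17)-en-15-oate F1. Ozonolysis (O3, CH2Cl2/MeOH, −78 °C; Me2S) should give the nor-ketone methyl (5R,9S,10R,13R)-8-oxo-17-norlabdan-15-oate F2. Triflation under non-basic, equilibrating conditions (Tf2O, 2,6-di-tert-butyl-4-methylpyridine, CH2Cl2, 0 °C → rt) is expected to favour the more substituted enol triflate, methyl (5R,10R,13R)-8-(trifluoromethanesulfonyloxy)-17-norlabd-8-en-15-oate F3, which is purified at this stage. Cuprate coupling (Me2CuLi, THF, −20 °C) puts the C17 methyl back to give methyl (5R,10R,13R)-labd-8-en-15-oate F4, and LiOH in THF/H2O returns acid 9.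

Step 10. Acyl migration may follow the deprotection: once the sn-3 hydroxyl is free, the sn-2 ester can move to it on the catalyst surface, on silica or on standing. Slow reduction or migration of the C8=C9 olefin under hydrogen is also possible. Fallback, setting out from acid 9 and coming back at target 13, replaces the benzyl ether by a 4-methoxybenzyl ether that is removed oxidatively. (S)-Glycidol is alkylated (NaH, 4-methoxybenzyl chloride, THF, 0 °C) to (R)-4-methoxybenzyl glycidyl ether F5. Opening with AcOH as in step 8 gives (2S)-2-hydroxy-3-(4-methoxybenzyloxy)propyl acetate F6. Esterification with 9 as in step 9 gives (2S)-1-acetoxy-3-(4-methoxybenzyloxy)propan-2-yl (5R,10R,13R)-labd-8-en-15-oate F7. DDQ in CH2Cl2/pH 7 buffer at 0 °C should then release 13 without hydrogen and without acid or base.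

**Further compounds**

F0 | step 3 | none | none
F1 | step 7 | methyl (5R,9R,10R,13R)-labd-8(17)-en-15-oate | COC(=O)C[C@H](C)CC[C@@H]1C(=C)CC[C@@H]2C(C)(C)CCC[C@@]12C
F2 | step 7 | methyl (5R,9S,10R,13R)-8-oxo-17-norlabdan-15-oate | COC(=O)C[C@H](C)CC[C@@H]1C(=O)CC[C@@H]2C(C)(C)CCC[C@@]12C
F3 | step 7 | methyl (5R,10R,13R)-8-(trifluoromethanesulfonyloxy)-17-norlabd-8-en-15-oate | COC(=O)C[C@H](C)CCC1=C(OS(=O)(=O)C(F)(F)F)CC[C@@H]2C(C)(C)CCC[C@@]12C
F4 | step 7 | methyl (5R,10R,13R)-labd-8-en-15-oate | COC(=O)C[C@H](C)CCC1=C(C)CC[C@@H]2C(C)(C)CCC[C@@]12C
F5 | step 10 | (R)-4-methoxybenzyl glycidyl ether | C1[C@H](COCc2ccc(OC)cc2)O1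
F6 | step 10 | (2S)-2-hydroxy-3-(4-methoxybenzyloxy)propyl acetate | CC(=O)OC[C@H](COCc1ccc(OC)cc1)O
F7 | step 10 | (2S)-1-acetoxy-3-(4-methoxybenzyloxy)propan-2-yl (5R,10R,13R)-labd-8-en-15-oate | CC(=O)OC[C@H](COCc1ccc(OC)cc1)OC(=O)C[C@H](C)CCC1=C(C)CC[C@@H]2C(C)(C)CCC[C@@]12C
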